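## Retrosynthetic overview

1. Target 16 (3β,15-diformyloxy-labd-7-ene) ⇐ diol 15 ⇐ dipivalate 14; these last steps only exchange the ester groups.
2. 14 ⇐ monocyclic carbinol 12 by one cationic cascade: C4 shifts from C10 to the exocyclic carbinol carbon C5, which turns the cyclopentane C10–C4–C3–C2–C1 into ring A (C1–C2–C3–C4–C5–C10). The C10 cation is then attacked by the C8=C9 olefin (bond C9–C10, ring B) and ends as the C7=C8 olefin.
3. Enabling feature: in ring A the fully substituted C4 (gem-dimethyl) lies between C5 and the methyl-bearing C10. C4 is therefore the best migrating group, C10 becomes a tertiary cation exactly where a polyene cyclisation needs it, and the 1,2,2-trimethylcyclopentane with oxygen at C3 is the skeleton of camphoric acid.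
4. 12 ⇐ ketone 11 ⇐ methyl ketone 6 (from (1R,3S)-camphoric acid 1: C1–C5, C10, C18–C20 and the C3 stereocenter) + allylic bromide 10 (from (S)-citronellol 7: C7–C9, C11–C17 and the C13 stereocenter).
5. Ring order: cyclopentane from the chiral pool → ring A by ring expansion → ring B, the last two both in step 11.

Key step: step 11

Remark: (1R,3S)-(+)-camphoric acid and (S)-(−)-citronellol are taken as commercial single enantiomers; C1–C20 in the text are labdane positions of the target, used for the precursors as well.

## Route

Step 1
Reactants: 1 (1R,3S)-(+)-camphoric acid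
Product: 2 (1R,5S)-1,8,8-trimethyl-3-oxabicyclo[3.2.1]octane-2,4-dione (camphoric anhydride)
Conditions: Ac2O, reflux; distil off AcOH/Ac2O
Reagents that add atoms: none
Why: The cis-1,3-diacid should close to the bridged six-membered anhydride on dehydration with acetic anhydride, without touching a stereocenter.

Step 2
Reactants: 2 camphoric anhydride
Product: 3 (1R,3S)-3-acetyl-1,2,2-trimethylcyclopentane-1-carboxylic acid
Conditions: MeMgBr (1.05 eq, slow addition), THF, −78 °C; then 1 M HCl
Reagents that add atoms: methylmagnesium bromide, C[Mg]Br
Why: Grignard acylation by a cyclic anhydride should take place at the carbonyl on the CH carbon, not at the neopentyl carbonyl on the quaternary carbon, and the tetrahedral magnesium adduct should resist a second addition at −78 °C, so the configuration at the ring CH is kept.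

Step 3
Reactants: 3 keto acid
Product: 4 (1R,3S)-3-acetoxy-1,2,2-trimethylcyclopentane-1-carboxylic acid
Conditions: mCPBA, CF3CO2H (cat.), CH2Cl2, 0 °C → rt
Reagents that add atoms: 3-chloroperbenzoic acid, OOC(=O)c1cccc(Cl)c1
Why: In the Baeyer–Villiger oxidation the secondary ring carbon migrates in preference to methyl and with retention, which places oxygen on the future C3 with the configuration of the target (3S).

Step 4
Reactants: 4 acetoxy acid
Product: 5 1-[(1R,3S)-3-hydroxy-1,2,2-trimethylcyclopentyl]ethan-1-one
Conditions: MeLi (6 eq), THF/Et2O, 0 °C → rt; inverse quench into cold 1 M HCl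
Reagents that add atoms: methyllithium, [Li]C
Why: Addition of MeLi to the lithium carboxylate should stop at the gem-dialkoxide, which gives the methyl ketone only on work-up (ketone synthesis from a carboxylic acid), while the excess reagent removes the acetate.

Step 5
Reactants: 5 hydroxy ketone
Product: 6 (1S,3R)-3-acetyl-2,2,3-trimethylcyclopentyl pivalate
Conditions: PivCl, pyridine, DMAP (cat.), CH2Cl2, 0 → 40 °C
Reagents that add atoms: pivaloyl chloride, CC(C)(C)C(=O)Cl
Why: DMAP-catalysed acylation of the hindered secondary alcohol should give an ester that survives LDA, borane and triflation and is a poor neighbouring group in step 11.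

Step 6
Reactants: 7 (S)-(−)-citronellol
Product: 8 (3S)-3,7-dimethyloct-6-en-1-yl pivalate
Conditions: PivCl, pyridine, CH2Cl2, 0 °C → rt
Reagents that add atoms: pivaloyl chloride, CC(C)(C)C(=O)Cl
Why: Standard acylation of a primary alcohol; the C13 stereocenter of the target is carried in unchanged.

Step 7
Reactants: 8 citronellyl pivalate
Product: 9 (3S,6E)-8-hydroxy-3,7-dimethyloct-6-en-1-yl pivalate
Conditions: SeO2 (0.3 eq), t-BuOOH (70 % aq.), salicylic acid (cat.), CH2Cl2, rt
Reagents that add atoms: tert-butyl hydroperoxide, CC(C)(C)OO (terminal oxidant; the oxygen is relayed by catalytic selenium dioxide, O=[Se]=O)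
Why: Selenium dioxide allylic oxidation (ene reaction, then [2,3]-sigmatropic shift) attacks the (E)-methyl of a gem-dimethyl trisubstituted olefin and should give the (E)-allylic alcohol.

Step 8
Reactants: 9 allylic alcohol
Product: 10 (3S,6E)-8-bromo-3,7-dimethyloct-6-en-1-yl pivalate
Conditions: CBr4, PPh3, CH2Cl2, 0 °C
Reagents that add atoms: carbon tetrabromide, BrC(Br)(Br)Br
Why: The Appel reaction should convert the primary allylic alcohol into the bromide under neutral conditions, without allylic transposition or loss of olefin geometry.

Step 9
Reactants: 6 methyl ketone (1.2 eq); 10 allylic bromide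
Product: 11 (3S,6E)-3,7-dimethyl-10-oxo-10-[(1R,3S)-1,2,2-trimethyl-3-(pivaloyloxy)cyclopentyl]dec-6-en-1-yl pivalate
Conditions: LDA, THF, −78 °C; then 10, DMPU, −78 → −20 °C
Reagents that add atoms: none
Why: The ketone can enolise only at its methyl group (the other α-carbon is quaternary), so SN2 alkylation of the lithium enolate by the primary allylic bromide should form the C6–C7 bond with the E olefin intact.

Step 10
Reactants: 11 ketone
Product: 12 (3S,6E,10S)-10-hydroxy-3,7-dimethyl-10-[(1R,3S)-1,2,2-trimethyl-3-(pivaloyloxy)cyclopentyl]dec-6-en-1-yl pivalate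
Conditions: (R)-Me-CBS (20 mol %), catecholborane, toluene, −40 °C; then MeOH, aq. NaOH
Reagents that add atoms: none
Why: In the Corey–Bakshi–Shibata reduction the tert-alkyl group acts as the large substituent, so the (R)-catalyst should deliver hydride to give the (S)-carbinol at C5 under reagent control, and catecholborane at low temperature leaves the olefin and the esters alone.

Step 11
Reactants: 12 (10S)-carbinol
Product: 14 (3S,5R,9S,10R,13S)-labd-7-ene-3,15-diyl dipivalate, via secondary triflate 13 (not isolated)
Conditions: Tf2O, 2,6-di-tert-butyl-4-methylpyridine, CH2Cl2, −78 °C; then (CF3)2CHOH, −78 → 0 °C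
Reagents that add atoms: none
Why: Proposed new method: the carbinol is triflated in situ and the neopentyl-type secondary triflate 13 should ionise only with anchimeric assistance, the ring bond C10–C4 anti to the leaving group shifting to C5 (Wagner–Meerwein 1,2-alkyl shift), which enlarges the cyclopentane C10–C4–C3–C2–C1 to the six-membered ring A and leaves a tertiary cation at C10; this cation is taken by the C8=C9 olefin in a 6-endo-trig cation–olefin closure of ring B (bond C9–C10), and the C8 cation loses the axial C7 proton to give the C7=C8 olefin. The closest known reaction types are the solvolytic ring enlargement of 1-alkylcyclopentylcarbinyl sulfonates to cyclohexyl cations and the second ring closure of a biomimetic polyene cyclisation, which starts from this same monocyclic tertiary cation; their coupling in one flask is the untested part. Ring A thus forms by ring expansion (inversion at the migration terminus C5) and ring B by chair-like 6-endo attack. C5 is controlled by the (S)-carbinol through the stereospecific backside shift, and C10 and C9 by a chair–chair transition state in which the C3 pivalate and the C5 chain are equatorial, the olefin bonds to C10 on the face away from the axial C4 methyl (trans fusion) and its E geometry places C11 equatorial; the configuration of the old quaternary carbon is erased and therefore does not matter. The step needs C4 to migrate instead of C1 or the methyl group, which the substrate secures because C4 is the only fully substituted neighbour (best bridging group) and its shift relieves the C10/C4 quaternary–quaternary strain; it also needs carbon and not oxygen to capture the cations, for which the weakly donating, geometrically remote pivalate and the non-nucleophilic triflate, base and solvent were chosen.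

Step 12
Reactants: 14 dipivalate
Product: 15 (3S,5R,9S,10R,13S)-labd-7-ene-3,15-diol
Conditions: LiAlH4, THF, 0 °C → rt; aqueous NaOH work-up
Reagents that add atoms: none
Why: Hydride reduction should cleave both hindered pivalates, while the trisubstituted olefin and all stereocenters are inert to the reagent.

Step 13
Reactants: 15 diol
Product: 16 (3S,5R,9S,10R,13S)-labd-7-ene-3,15-diyl diformate (target)
Conditions: acetic formic anhydride (preformed), pyridine, CH2Cl2, 0 °C → rt
Reagents that add atoms: acetic formic anhydride, CC(=O)OC=O
Why: The mixed anhydride transfers its more electrophilic formyl group, so the primary and the equatorial 3β-hydroxyl should both be formylated under mild, non-acidic conditions that leave the C7=C8 olefin in place.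

## Compound list

1 | (1R,3S)-(+)-camphoric acid [(1R,3S)-1,2,2-trimethylcyclopentane-1,3-dicarboxylic acid] | OC(=O)[C@H]1CC[C@@](C)(C(=O)O)C1(C)C | starting material
2 | (1R,5S)-1,8,8-trimethyl-3-oxabicyclo[3.2.1]octane-2,4-dione (camphoric anhydride) | CC1(C)[C@@H]2CC[C@@]1(C)C(=O)OC2=O | intermediate
3 | (1R,3S)-3-acetyl-1,2,2-trimethylcyclopentane-1-carboxylic acid | CC(=O)[C@H]1CC[C@@](C)(C(=O)O)C1(C)C | intermediate
4 | (1R,3S)-3-acetoxy-1,2,2-trimethylcyclopentane-1-carboxylic acid | CC(=O)O[C@H]1CC[C@@](C)(C(=O)O)C1(C)C | intermediate
5 | 1-[(1R,3S)-3-hydroxy-1,2,2-trimethylcyclopentyl]ethan-1-one | O[C@H]1CC[C@@](C)(C(C)=O)C1(C)C | intermediate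
6 | (1S,3R)-3-acetyl-2,2,3-trimethylcyclopentyl pivalate | CC(C)(C)C(=O)O[C@H]1CC[C@@](C)(C(C)=O)C1(C)C | intermediate
7 | (S)-(−)-citronellol [(3S)-3,7-dimethyloct-6-en-1-ol] | OCC[C@@H](C)CCC=C(C)C | starting material
8 | (3S)-3,7-dimethyloct-6-en-1-yl pivalate | CC(C)(C)C(=O)OCC[C@@H](C)CCC=C(C)C | intermediate
9 | (3S,6E)-8-hydroxy-3,7-dimethyloct-6-en-1-yl pivalate | CC(C)(C)C(=O)OCC[C@@H](C)CC/C=C(\C)CO | intermediate
10 | (3S,6E)-8-bromo-3,7-dimethyloct-6-en-1-yl pivalate | CC(C)(C)C(=O)OCC[C@@H](C)CC/C=C(\C)CBr | intermediate
11 | (3S,6E)-3,7-dimethyl-10-oxo-10-[(1R,3S)-1,2,2-trimethyl-3-(pivaloyloxy)cyclopentyl]dec-6-en-1-yl pivalate | CC(C)(C)C(=O)OCC[C@@H](C)CC/C=C(C)/CCC(=O)[C@]1(C)CC[C@H](OC(=O)C(C)(C)C)C1(C)C | intermediate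
12 | (3S,6E,10S)-10-hydroxy-3,7-dimethyl-10-[(1R,3S)-1,2,2-trimethyl-3-(pivaloyloxy)cyclopentyl]dec-6-en-1-yl pivalate | CC(C)(C)C(=O)OCC[C@@H](C)CC/C=C(C)/CC[C@H](O)[C@]1(C)CC[C@H](OC(=O)C(C)(C)C)C1(C)C | intermediate
13 | (10S)-trifluoromethanesulfonate of 12 (not isolated) | CC(C)(C)C(=O)OCC[C@@H](C)CC/C=C(C)/CC[C@H](OS(=O)(=O)C(F)(F)F)[C@]1(C)CC[C@H](OC(=O)C(C)(C)C)C1(C)C | intermediate
14 | (3S,5R,9S,10R,13S)-labd-7-ene-3,15-diyl dipivalate | CC1=CC[C@H]2C(C)(C)[C@@H](OC(=O)C(C)(C)C)CC[C@]2(C)[C@H]1CC[C@H](C)CCOC(=O)C(C)(C)C | intermediate
15 | (3S,5R,9S,10R,13S)-labd-7-ene-3,15-diol | CC1=CC[C@H]2C(C)(C)[C@@H](O)CC[C@]2(C)[C@H]1CC[C@H](C)CCO | intermediate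
16 | (3S,5R,9S,10R,13S)-labd-7-ene-3,15-diyl diformate | CC1=CC[C@H]2C(C)(C)[C@@H](OC=O)CC[C@]2(C)[C@H]1CC[C@H](C)CCOC=O | target

## Step count and risks

Total step count: 13. Longest linear sequence: 10 steps (steps 1–5 and 9–13); steps 6–8 form the side-chain branch.

Steps most likely to fail:

Step 11 (Proposed new method). The cascade may leave the intended path in three ways: a ring bond other than C10–C4 or the methyl group may migrate during ionisation; the monocyclic C10 cation may lose a proton before ring B closes; or the final C8 cation may be deprotonated unselectively toward the exocyclic or tetrasubstituted olefin. The fallback separates the two events and uses known chemistry. It sets out from 12, which is converted with MsCl/Et3N into the (10S)-mesylate F1. Buffered solvolysis of F1 (2,6-lutidine, aqueous acetone, 60 °C) is the known Wagner–Meerwein ring enlargement of a cyclopentylcarbinyl sulfonate and should end, by proton loss from the C10 cation, in the ring-enlarged tetrasubstituted cyclohexene F2; its double-bond isomers are protonated to the same cation. F2 is then cyclised with chlorosulfonic acid in 2-nitropropane at −78 °C, the known acid cyclisation of monocyclic 1,5-dienes of the cyclofarnesyl type. Protonation at C5 and attack of the olefin at C10 should occur through the chair with the equatorial pivalate, and low-temperature strong-acid conditions favour the ring-trisubstituted olefin. The fallback returns to the route at 14.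

Step 10. Hydride delivery may show poor facial selectivity, because the ketone is flanked by a quaternary stereocenter whose own bias can oppose the catalyst and because the hindered carbonyl may coordinate weakly; slow reduction would also give hydroboration of the olefin time to compete. The fallback gives up reagent control. It sets out from 11, which is reduced with NaBH4 in MeOH to both carbinols. Chromatography should provide 12, and the (10R)-carbinol F3 is oxidised back to 11 with Dess–Martin periodinane and recycled. The fallback returns to the route at 12.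

Step 2. A second methyl addition to the newly formed ketone (leading to a lactone) or enolisation next to it may erode the mono-addition. The fallback sets out from 2, which is opened at the same less hindered carbonyl with N,O-dimethylhydroxylamine hydrochloride and pyridine to the N-methoxy-N-methylamide acid F4. Its chelated tetrahedral adduct should stop MeMgBr (3 eq, THF, 0 °C) at the ketone stage (Weinreb ketone synthesis). The fallback returns to the route at 3.

## Further compounds

F1 | step 11 | (3S,6E,10S)-10-(methanesulfonyloxy)-3,7-dimethyl-10-[(1R,3S)-1,2,2-trimethyl-3-(pivaloyloxy)cyclopentyl]dec-6-en-1-yl pivalate | CC(C)(C)C(=O)OCC[C@@H](C)CC/C=C(C)/CC[C@H](OS(C)(=O)=O)[C@]1(C)CC[C@H](OC(=O)C(C)(C)C)C1(C)C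
F2 | step 11 | (3S,6E)-3,7-dimethyl-9-[(5S)-2,6,6-trimethyl-5-(pivaloyloxy)cyclohex-1-en-1-yl]non-6-en-1-yl pivalate | CC1=C(CC/C(C)=C/CC[C@H](C)CCOC(=O)C(C)(C)C)C(C)(C)[C@@H](OC(=O)C(C)(C)C)CC1
F3 | step 10 | (3S,6E,10R)-10-hydroxy-3,7-dimethyl-10-[(1R,3S)-1,2,2-trimethyl-3-(pivaloyloxy)cyclopentyl]dec-6-en-1-yl pivalate | CC(C)(C)C(=O)OCC[C@@H](C)CC/C=C(C)/CC[C@@H](O)[C@]1(C)CC[C@H](OC(=O)C(C)(C)C)C1(C)C
F4 | step 2 | (1R,3S)-3-[methoxy(methyl)carbamoyl]-1,2,2-trimethylcyclopentane-1-carboxylic acid | CON(C)C(=O)[C@H]1CC[C@@](C)(C(=O)O)C1(C)C
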